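**Plan** (germacrane numbering: ring C1–C10 with C1=C10 carrying the C14 methyl, C4=C5 carrying C15H2–O–ester, C6–OH, C7, C8–O; lactone C8–O–C12(=O)–C11(=C13H2)–C7)

- Retrosynthesis cuts, in order: the side-chain O–TBS bond; C6–C7 (ten-membered ring, opened to a C6 enal and an α-(bromomethyl)butenolide); the butenolide C7=C11 bond (RCM) and the C8–O acyl bond; C4–C15 (a (Z)-C4 iodide plus the complete acyloxymethyl side chain as its zinc reagent); C1–C2 (iodo-dienol 9 plus a C5 alkynylzinc).
- Forward: the open chain is joined first (C1–C2), the side chain is then attached at C4, the five-membered butenolide is closed by RCM, and the ten-membered carbocycle with its exocyclic methylene is closed last (C6–C7).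
- Feature that allows the C4–C15 coupling: O6 is allylic to C4=C5, so in the open chain C6 is the CH2OH of a propargylic alcohol on C4≡C5. Its alkoxide directs trans-hydroalumination (H to C5, Al then I to C4), which puts C3 trans to C6, the ring-E geometry. C15 bears only O and H, so it can be delivered as an α-acyloxymethylzinc without β-hydrogen, and the whole 4-hydroxytiglate enters already esterified on C15.
- Stereochemistry: C8 comes from (S)-epichlorohydrin; C7 (attack anti to C9 on the butenolide, trans-lactone) and C6 (chair chromium transition state) are set in the ring closure; C1=C10 (E) comes from carboalumination and the side-chain (E)-alkene from a Wittig reaction.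

Key step: step 15

**Route**

Step 1
Reactants: 1 (S)-epichlorohydrin; 2 ethynyl(trimethyl)silane
Product: 4 (2S)-1-chloro-5-(trimethylsilyl)pent-4-yn-2-ol, via lithium (trimethylsilyl)acetylide 3 (not isolated)
Conditions: n-BuLi, THF, −78 °C; BF3·OEt2; then 1, −78 °C
Reagents that add atoms: none
Why: Yamaguchi alkynylation: the BF3-activated epoxide is opened at its unsubstituted CH2 by the lithium acetylide, so the C–O stereocentre (the later C8) is carried over from 1 unchanged.

Step 2
Reactants: 4 (2S)-1-chloro-5-(trimethylsilyl)pent-4-yn-2-ol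
Product: 6 (3S)-6-(trimethylsilyl)hex-1-en-5-yn-3-ol, via terminal epoxide 5 (not isolated)
Conditions: Me3S+ I− (4 equiv), n-BuLi (3.8 equiv), THF, −20 °C to rt
Reagents that add atoms: trimethylsulfonium iodide, C[S+](C)C.[I-]
Why: The alkoxide closes the terminal epoxide (intramolecular Williamson reaction), dimethylsulfonium methylide opens it at CH2 and the derived ylide eliminates Me2S (one-carbon epoxide-to-allylic-alcohol homologation); no bond to the stereocentre is broken.

Step 3
Reactants: 6 (3S)-6-(trimethylsilyl)hex-1-en-5-yn-3-ol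
Product: 7 (3S)-hex-1-en-5-yn-3-ol
Conditions: K2CO3, MeOH, 0 °C to rt (volatile product, handled in solution)
Reagents that add atoms: none
Why: Base-catalysed methanolysis of the alkynyl C–Si bond (protodesilylation) frees the terminal alkyne without touching the allylic alcohol.

Step 4
Reactants: 7 (3S)-hex-1-en-5-yn-3-ol
Product: 9 (3S,5E)-6-iodo-5-methylhexa-1,5-dien-3-ol, via alkenyl(dimethyl)alane 8 (not isolated)
Conditions: Me3Al (3 equiv), Cp2ZrCl2 (25 mol%), CH2Cl2, 0 °C to rt; then I2, THF, −30 °C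
Reagents that add atoms: trimethylaluminium, C[Al](C)C; iodine, II
Why: Negishi zirconium-catalysed carboalumination adds CH3 and Al syn across the terminal alkyne (CH3 to the internal carbon) and iodinolysis of the C–Al bond with retention should give the (E)-iodide, which fixes the C1=C10 geometry; the vinyl group next to the aluminium alkoxide is much less reactive.

Step 5
Reactants: 10 tert-butyl(dimethyl)(prop-2-yn-1-yloxy)silane
Product: 12 5-[(tert-butyldimethylsilyl)oxy]pent-3-yn-1-ol, via lithium acetylide 11 (not isolated)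
Conditions: n-BuLi, THF, −78 °C; BF3·OEt2; ethylene oxide, −78 °C
Reagents that add atoms: ethylene oxide, C1CO1
Why: BF3-promoted opening of ethylene oxide by the lithium acetylide (Yamaguchi alkynylation) should give the homopropargylic alcohol carrying C2–C6.

Step 6
Reactants: 12 5-[(tert-butyldimethylsilyl)oxy]pent-3-yn-1-ol
Product: 13 tert-butyl[(5-iodopent-2-yn-1-yl)oxy]dimethylsilane
Conditions: I2, PPh3, imidazole, CH2Cl2, 0 °C
Reagents that add atoms: iodine, II
Why: Appel-type (Garegg–Samuelsson) iodination of the primary alcohol; the silyl ether and the alkyne are inert.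

Step 7
Reactants: 13 tert-butyl[(5-iodopent-2-yn-1-yl)oxy]dimethylsilane; 9 (3S,5E)-6-iodo-5-methylhexa-1,5-dien-3-ol
Product: 15 (3S,5E)-11-[(tert-butyldimethylsilyl)oxy]-5-methylundeca-1,5-dien-9-yn-3-ol, via alkylzinc iodide 14 (not isolated)
Conditions: 13, Zn dust (activated), LiCl, THF, 40 °C; then 9, PdCl2(dppf) (5 mol%), THF, 45 °C
Reagents that add atoms: none
Why: Zinc inserts into the primary C–I bond and the alkylzinc iodide undergoes Negishi sp3–sp2 coupling with the alkenyl iodide with retention of the (E)-geometry (C1–C2 bond); the free secondary hydroxyl is tolerated by the organozinc halide.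

Step 8
Reactants: 15 (3S,5E)-11-[(tert-butyldimethylsilyl)oxy]-5-methylundeca-1,5-dien-9-yn-3-ol
Product: 16 (6E,9S)-7-methylundeca-6,10-dien-2-yne-1,9-diol
Conditions: TBAF, THF, 0 °C
Reagents that add atoms: none
Why: Fluoride cleavage of the silyl ether frees the propargylic hydroxyl needed to direct the next step.

Step 9
Reactants: 16 (6E,9S)-7-methylundeca-6,10-dien-2-yne-1,9-diol
Product: 18 (2Z,6E,9S)-3-iodo-7-methylundeca-2,6,10-triene-1,9-diol, via sodium alkenylalanate 17 (not isolated)
Conditions: Red-Al (3.5 equiv), THF, 0 °C to rt; EtOAc; then I2, THF, −78 to 0 °C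
Reagents that add atoms: iodine, II
Why: Hydroxyl-directed trans-hydroalumination of the propargylic alcohol puts Al on the distal carbon C4 within a five-membered alanate and H on C5 anti, and iodinolysis with retention should give only the (Z)-3-iodoallylic alcohol (C3 trans to C6); the isolated alkenes are not reduced.

Step 10
Reactants: 18 (2Z,6E,9S)-3-iodo-7-methylundeca-2,6,10-triene-1,9-diol
Product: 19 (3S,5E,9Z)-9-iodo-5-methyl-11-[(triethylsilyl)oxy]undeca-1,5,9-trien-3-ol
Conditions: TESCl (1.05 equiv), imidazole, CH2Cl2, −78 to −40 °C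
Reagents that add atoms: chlorotriethylsilane, CC[Si](Cl)(CC)CC
Why: Kinetic silylation of the primary allylic hydroxyl (C6–OH) in preference to the secondary one (C8–OH) at low temperature with one equivalent of silyl chloride.

Step 11
Reactants: 20 [(tert-butyldimethylsilyl)oxy]acetaldehyde; 21 ethyl 2-(triphenyl-λ5-phosphanylidene)propanoate
Product: 22 ethyl (2E)-4-[(tert-butyldimethylsilyl)oxy]-2-methylbut-2-enoate
Conditions: CH2Cl2, rt
Reagents that add atoms: none
Why: Wittig olefination with a stabilised α-methyl ylide, expected to be (E)-selective, sets the side-chain alkene geometry.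

Step 12
Reactants: 22 ethyl (2E)-4-[(tert-butyldimethylsilyl)oxy]-2-methylbut-2-enoate
Product: 23 (2E)-4-[(tert-butyldimethylsilyl)oxy]-2-methylbut-2-enoic acid
Conditions: LiOH·H2O, THF/MeOH/H2O, rt; then 1 M HCl to pH 3
Reagents that add atoms: lithium hydroxide, [Li+].[OH-]
Why: Saponification of the ethyl ester; the primary TBS ether is stable to aqueous hydroxide and the trisubstituted enoate does not isomerise.

Step 13
Reactants: 23 (2E)-4-[(tert-butyldimethylsilyl)oxy]-2-methylbut-2-enoic acid
Product: 24 chloromethyl (2E)-4-[(tert-butyldimethylsilyl)oxy]-2-methylbut-2-enoate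
Conditions: ClCH2OSO2Cl, NaHCO3, n-Bu4NHSO4 (cat.), CH2Cl2/H2O, 0 °C to rt
Reagents that add atoms: chloromethyl chlorosulfate, ClCOS(=O)(=O)Cl
Why: Phase-transfer O-alkylation of the carboxylate by chloromethyl chlorosulfate (chlorosulfate as leaving group), the standard access to chloromethyl esters.

Step 14
Reactants: 24 chloromethyl (2E)-4-[(tert-butyldimethylsilyl)oxy]-2-methylbut-2-enoate
Product: 25 iodomethyl (2E)-4-[(tert-butyldimethylsilyl)oxy]-2-methylbut-2-enoate
Conditions: NaI, acetone, rt, dark; used crude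
Reagents that add atoms: sodium iodide, [Na+].[I-]
Why: Finkelstein halide exchange, driven by precipitation of NaCl, gives the iodide needed for zinc insertion.

Step 15
Reactants: 25 iodomethyl (2E)-4-[(tert-butyldimethylsilyl)oxy]-2-methylbut-2-enoate; 19 (3S,5E,9Z)-9-iodo-5-methyl-11-[(triethylsilyl)oxy]undeca-1,5,9-trien-3-ol
Product: 27 (2Z)-2-[(3E,6S)-6-hydroxy-4-methylocta-3,7-dien-1-yl]-4-[(triethylsilyl)oxy]but-2-en-1-yl (2E)-4-[(tert-butyldimethylsilyl)oxy]-2-methylbut-2-enoate, via (acyloxymethyl)zinc iodide 26 (not isolated)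
Conditions: 25, Zn dust (activated), THF, 15–25 °C; then 19, Pd(OAc)2 (5 mol%), SPhos (10 mol%), THF, rt (2.5 equiv of 26, slow addition)
Reagents that add atoms: none
Why: Zinc inserts into the C–I bond of 25 to give the carbonyl-chelated (acyloxymethyl)zinc iodide 26, which has no β-hydrogen; Pd(0) adds oxidatively to the C4–I bond of 19 with retention, 26 transmetalates and reductive elimination forms C4–C15. The closest known reaction types are the Negishi coupling of (acyloxymethyl)zinc iodides with aryl and heteroaryl halides and the Negishi coupling of (Z)-3-iodoallylic alcohol derivatives with alkylzinc halides in trisubstituted-olefin synthesis. No ring is closed and no stereocentre is created; the C4=C5 geometry (C3 trans to C6, the ring-E arrangement) is transferred from 19 by retention. The step needs chemoselectivity for C–I over the esters, the enoate and the free C8–OH, which the low basicity of the organozinc halide and the biarylphosphine catalyst should provide. It also needs the new allylic ester not to ionise to a π-allylpalladium species, which room temperature, the bulky ligand and the much faster C–I oxidative addition should secure. The whole 4-hydroxytiglate arrives as an ester on C15, so the C15 oxygen never has to be told apart from the C6 and C8 hydroxyls.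

Step 16
Reactants: 28 ethyl 2-(hydroxymethyl)prop-2-enoate
Product: 29 ethyl 2-{[(triethylsilyl)oxy]methyl}prop-2-enoate
Conditions: TESCl, imidazole, CH2Cl2, 0 °C
Reagents that add atoms: chlorotriethylsilane, CC[Si](Cl)(CC)CC
Why: Routine silylation of the primary allylic alcohol.

Step 17
Reactants: 29 ethyl 2-{[(triethylsilyl)oxy]methyl}prop-2-enoate
Product: 30 2-{[(triethylsilyl)oxy]methyl}prop-2-enoic acid
Conditions: LiOH·H2O, THF/H2O, 0 °C; then cold 0.5 M HCl to pH 4
Reagents that add atoms: lithium hydroxide, [Li+].[OH-]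
Why: Saponification at 0 °C with careful acidification, under which the primary TES ether is expected to survive.

Step 18
Reactants: 27 (key-step product, free C8–OH); 30 2-{[(triethylsilyl)oxy]methyl}prop-2-enoic acid
Product: 31 (2Z)-2-[(3E,6S)-4-methyl-6-({2-[(triethylsilyloxy)methyl]prop-2-enoyl}oxy)octa-3,7-dien-1-yl]-4-[(triethylsilyl)oxy]but-2-en-1-yl (2E)-4-[(tert-butyldimethylsilyl)oxy]-2-methylbut-2-enoate
Conditions: DCC, DMAP (cat.), CH2Cl2, 0 °C to rt
Reagents that add atoms: none
Why: Steglich esterification of the only free hydroxyl (C8–OH) installs C11–C13 and the future lactone carbonyl C12.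

Step 19
Reactants: 31 (acrylate ester of the C8 vinyl carbinol)
Product: 32 (2Z)-2-{(3E)-4-methyl-5-[(2S)-5-oxo-4-{[(triethylsilyl)oxy]methyl}-2,5-dihydrofuran-2-yl]pent-3-en-1-yl}-4-[(triethylsilyl)oxy]but-2-en-1-yl (2E)-4-[(tert-butyldimethylsilyl)oxy]-2-methylbut-2-enoate
Conditions: Grubbs second-generation catalyst (10 mol%), toluene (5 mM), 80 °C
Reagents that add atoms: none
Why: Ring-closing metathesis: the ruthenium alkylidene initiates at the monosubstituted vinyl group on C8 and closes the five-membered butenolide onto the acrylate (C7=C11) with loss of ethene; the three trisubstituted alkenes do not compete and C8 is untouched.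

Step 20
Reactants: 32 (butenolide with two TES ethers)
Product: 33 (2Z)-4-hydroxy-2-{(3E)-5-[(2S)-4-(hydroxymethyl)-5-oxo-2,5-dihydrofuran-2-yl]-4-methylpent-3-en-1-yl}but-2-en-1-yl (2E)-4-[(tert-butyldimethylsilyl)oxy]-2-methylbut-2-enoate
Conditions: PPTS (cat.), MeOH/CH2Cl2, 0 °C
Reagents that add atoms: none
Why: Acid-catalysed methanolysis removes both primary TES ethers far faster than the TBS ether, exposing C6–OH and C13–OH.

Step 21
Reactants: 33 (C6/C13 diol)
Product: 34 (2Z)-2-{(3E)-5-[(2S)-4-(hydroxymethyl)-5-oxo-2,5-dihydrofuran-2-yl]-4-methylpent-3-en-1-yl}-4-oxobut-2-en-1-yl (2E)-4-[(tert-butyldimethylsilyl)oxy]-2-methylbut-2-enoate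
Conditions: MnO2 (activated), CH2Cl2, rt; used directly
Reagents that add atoms: none
Why: MnO2 oxidation of the allylic alcohol on the electron-rich trisubstituted alkene (C6) should be much faster than that of the hydroxymethyl group on the electron-poor butenolide (C13), giving the enal with its geometry intact under neutral conditions.

Step 22
Reactants: 34 (C6 enal, C13 alcohol)
Product: 35 (2Z)-2-{(3E)-5-[(2S)-4-(bromomethyl)-5-oxo-2,5-dihydrofuran-2-yl]-4-methylpent-3-en-1-yl}-4-oxobut-2-en-1-yl (2E)-4-[(tert-butyldimethylsilyl)oxy]-2-methylbut-2-enoate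
Conditions: NBS, Me2S, CH2Cl2, −20 to 0 °C; used directly
Reagents that add atoms: N-bromosuccinimide, O=C1CCC(=O)N1Br
Why: Corey–Kim bromination converts the allylic alcohol into the bromide via an alkoxysulfonium salt without affecting the aldehyde; either allylic bromide regioisomer would lead to the same allylchromium species.

Step 23
Reactants: 35 (bromo enal)
Product: 37 [(3aS,4R,5Z,9E,11aS)-4-hydroxy-10-methyl-3-methylidene-2-oxo-2,3,3a,4,7,8,11,11a-octahydrocyclodeca[b]furan-6-yl]methyl (2E)-4-[(tert-butyldimethylsilyl)oxy]-2-methylbut-2-enoate, via allylchromium(III) species 36 (not isolated)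
Conditions: CrCl2 (8 equiv), THF (2 mM, slow addition of 35), rt; pH 7 work-up
Reagents that add atoms: none
Why: Nozaki–Hiyama–Kishi-type allylation: Cr(II) turns the allylic bromide into allylchromium 36, which adds through its γ-carbon C7 to the C6 aldehyde in a chair six-membered transition state (10-exo-trig closure) and creates the exocyclic C11=C13 methylene; C7 is set by attack on the butenolide face anti to the C8–C9 bond (trans-lactone) and C6 by the equatorial placement of C5 in the chair (anti adduct, 6R), a geometry that matches the crown conformation of trans-fused E,E-germacranolides, while the allylic ester, enoate and silyl ether are inert to Cr(II).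

Step 24
Reactants: 37 (O-TBS-protected target)
Product: 38 [(3aS,4R,5Z,9E,11aS)-4-hydroxy-10-methyl-3-methylidene-2-oxo-2,3,3a,4,7,8,11,11a-octahydrocyclodeca[b]furan-6-yl]methyl (2E)-4-hydroxy-2-methylbut-2-enoate
Conditions: HF·pyridine, pyridine, THF, 0 °C to rt
Reagents that add atoms: none
Why: Buffered fluoride desilylation of the primary TBS ether under non-basic conditions, which should avoid acyl migration, translactonisation and conjugate addition to the α-methylene lactone.

**Compound list**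

1 | (S)-epichlorohydrin, (2S)-2-(chloromethyl)oxirane | ClC[C@@H]1CO1 | starting material
2 | ethynyl(trimethyl)silane | C#C[Si](C)(C)C | starting material
3 | lithium (trimethylsilyl)acetylide (not isolated) | [Li]C#C[Si](C)(C)C | intermediate
4 | (2S)-1-chloro-5-(trimethylsilyl)pent-4-yn-2-ol | O[C@H](CCl)CC#C[Si](C)(C)C | intermediate
5 | (2S)-2-[3-(trimethylsilyl)prop-2-yn-1-yl]oxirane (not isolated) | C[Si](C)(C)C#CC[C@H]1CO1 | intermediate
6 | (3S)-6-(trimethylsilyl)hex-1-en-5-yn-3-ol | O[C@H](C=C)CC#C[Si](C)(C)C | intermediate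
7 | (3S)-hex-1-en-5-yn-3-ol | O[C@H](C=C)CC#C | intermediate
8 | (E)-alkenyl(dimethyl)alane from 7, hydroxyl as dimethylaluminium alkoxide (not isolated) | C[Al](C)O[C@H](C=C)C/C(C)=C/[Al](C)C | intermediate
9 | (3S,5E)-6-iodo-5-methylhexa-1,5-dien-3-ol | O[C@H](C=C)C/C(C)=C/I | intermediate
10 | tert-butyl(dimethyl)(prop-2-yn-1-yloxy)silane | C#CCO[Si](C)(C)C(C)(C)C | starting material
11 | lithium acetylide of 10 (not isolated) | [Li]C#CCO[Si](C)(C)C(C)(C)C | intermediate
12 | 5-[(tert-butyldimethylsilyl)oxy]pent-3-yn-1-ol | OCCC#CCO[Si](C)(C)C(C)(C)C | intermediate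
13 | tert-butyl[(5-iodopent-2-yn-1-yl)oxy]dimethylsilane | ICCC#CCO[Si](C)(C)C(C)(C)C | intermediate
14 | {5-[(tert-butyldimethylsilyl)oxy]pent-3-yn-1-yl}zinc iodide (not isolated) | I[Zn]CCC#CCO[Si](C)(C)C(C)(C)C | intermediate
15 | (3S,5E)-11-[(tert-butyldimethylsilyl)oxy]-5-methylundeca-1,5-dien-9-yn-3-ol | O[C@H](C=C)C/C(C)=C/CCC#CCO[Si](C)(C)C(C)(C)C | intermediate
16 | (6E,9S)-7-methylundeca-6,10-dien-2-yne-1,9-diol | O[C@H](C=C)C/C(C)=C/CCC#CCO | intermediate
17 | sodium alkenylalanate: five-membered 2,5-dihydro-1,2-oxaluminole through C4–Al and O6, C8–O as hydridoaluminate (not isolated) | [Na+].[Na+].COCCO[AlH-](OCCOC)O[C@H](C=C)C/C(C)=C/CCC1=CCO[Al-]1(OCCOC)OCCOC | intermediate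
18 | (2Z,6E,9S)-3-iodo-7-methylundeca-2,6,10-triene-1,9-diol | O[C@H](C=C)C/C(C)=C/CC/C(I)=C/CO | intermediate
19 | (3S,5E,9Z)-9-iodo-5-methyl-11-[(triethylsilyl)oxy]undeca-1,5,9-trien-3-ol | O[C@H](C=C)C/C(C)=C/CC/C(I)=C/CO[Si](CC)(CC)CC | intermediate
20 | [(tert-butyldimethylsilyl)oxy]acetaldehyde | O=CCO[Si](C)(C)C(C)(C)C | starting material
21 | ethyl 2-(triphenyl-λ5-phosphanylidene)propanoate | CCOC(=O)C(C)=P(c1ccccc1)(c1ccccc1)c1ccccc1 | starting material
22 | ethyl (2E)-4-[(tert-butyldimethylsilyl)oxy]-2-methylbut-2-enoate | CCOC(=O)/C(C)=C/CO[Si](C)(C)C(C)(C)C | intermediate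
23 | (2E)-4-[(tert-butyldimethylsilyl)oxy]-2-methylbut-2-enoic acid | OC(=O)/C(C)=C/CO[Si](C)(C)C(C)(C)C | intermediate
24 | chloromethyl (2E)-4-[(tert-butyldimethylsilyl)oxy]-2-methylbut-2-enoate | ClCOC(=O)/C(C)=C/CO[Si](C)(C)C(C)(C)C | intermediate
25 | iodomethyl (2E)-4-[(tert-butyldimethylsilyl)oxy]-2-methylbut-2-enoate | ICOC(=O)/C(C)=C/CO[Si](C)(C)C(C)(C)C | intermediate
26 | ({[(2E)-4-[(tert-butyldimethylsilyl)oxy]-2-methylbut-2-enoyl]oxy}methyl)zinc iodide (not isolated) | I[Zn]COC(=O)/C(C)=C/CO[Si](C)(C)C(C)(C)C | intermediate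
27 | (2Z)-2-[(3E,6S)-6-hydroxy-4-methylocta-3,7-dien-1-yl]-4-[(triethylsilyl)oxy]but-2-en-1-yl (2E)-4-[(tert-butyldimethylsilyl)oxy]-2-methylbut-2-enoate | O[C@H](C=C)C/C(C)=C/CC/C(COC(=O)/C(C)=C/CO[Si](C)(C)C(C)(C)C)=C/CO[Si](CC)(CC)CC | intermediate
28 | ethyl 2-(hydroxymethyl)prop-2-enoate | C=C(CO)C(=O)OCC | starting material
29 | ethyl 2-{[(triethylsilyl)oxy]methyl}prop-2-enoate | C=C(CO[Si](CC)(CC)CC)C(=O)OCC | intermediate
30 | 2-{[(triethylsilyl)oxy]methyl}prop-2-enoic acid | C=C(CO[Si](CC)(CC)CC)C(=O)O | intermediate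
31 | (2Z)-2-[(3E,6S)-4-methyl-6-({2-[(triethylsilyloxy)methyl]prop-2-enoyl}oxy)octa-3,7-dien-1-yl]-4-[(triethylsilyl)oxy]but-2-en-1-yl (2E)-4-[(tert-butyldimethylsilyl)oxy]-2-methylbut-2-enoate | C=C(CO[Si](CC)(CC)CC)C(=O)O[C@H](C=C)C/C(C)=C/CC/C(COC(=O)/C(C)=C/CO[Si](C)(C)C(C)(C)C)=C/CO[Si](CC)(CC)CC | intermediate
32 | (2Z)-2-{(3E)-4-methyl-5-[(2S)-5-oxo-4-{[(triethylsilyl)oxy]methyl}-2,5-dihydrofuran-2-yl]pent-3-en-1-yl}-4-[(triethylsilyl)oxy]but-2-en-1-yl (2E)-4-[(tert-butyldimethylsilyl)oxy]-2-methylbut-2-enoate | O1[C@H](C=C(CO[Si](CC)(CC)CC)C1=O)C/C(C)=C/CC/C(COC(=O)/C(C)=C/CO[Si](C)(C)C(C)(C)C)=C/CO[Si](CC)(CC)CC | intermediate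
33 | (2Z)-4-hydroxy-2-{(3E)-5-[(2S)-4-(hydroxymethyl)-5-oxo-2,5-dihydrofuran-2-yl]-4-methylpent-3-en-1-yl}but-2-en-1-yl (2E)-4-[(tert-butyldimethylsilyl)oxy]-2-methylbut-2-enoate | O1[C@H](C=C(CO)C1=O)C/C(C)=C/CC/C(COC(=O)/C(C)=C/CO[Si](C)(C)C(C)(C)C)=C/CO | intermediate
34 | (2Z)-2-{(3E)-5-[(2S)-4-(hydroxymethyl)-5-oxo-2,5-dihydrofuran-2-yl]-4-methylpent-3-en-1-yl}-4-oxobut-2-en-1-yl (2E)-4-[(tert-butyldimethylsilyl)oxy]-2-methylbut-2-enoate | O1[C@H](C=C(CO)C1=O)C/C(C)=C/CC/C(COC(=O)/C(C)=C/CO[Si](C)(C)C(C)(C)C)=C/C=O | intermediate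
35 | (2Z)-2-{(3E)-5-[(2S)-4-(bromomethyl)-5-oxo-2,5-dihydrofuran-2-yl]-4-methylpent-3-en-1-yl}-4-oxobut-2-en-1-yl (2E)-4-[(tert-butyldimethylsilyl)oxy]-2-methylbut-2-enoate | O1[C@H](C=C(CBr)C1=O)C/C(C)=C/CC/C(COC(=O)/C(C)=C/CO[Si](C)(C)C(C)(C)C)=C/C=O | intermediate
36 | allylchromium(III) dichloride derived from 35, Cr on C13 (not isolated) | O1[C@H](C=C(C[Cr](Cl)Cl)C1=O)C/C(C)=C/CC/C(COC(=O)/C(C)=C/CO[Si](C)(C)C(C)(C)C)=C/C=O | intermediate
37 | [(3aS,4R,5Z,9E,11aS)-4-hydroxy-10-methyl-3-methylidene-2-oxo-2,3,3a,4,7,8,11,11a-octahydrocyclodeca[b]furan-6-yl]methyl (2E)-4-[(tert-butyldimethylsilyl)oxy]-2-methylbut-2-enoate | C=C1C(=O)O[C@H]2C/C(C)=C/CC/C(COC(=O)/C(C)=C/CO[Si](C)(C)C(C)(C)C)=C/[C@@H](O)[C@H]12 | intermediate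
38 | [(3aS,4R,5Z,9E,11aS)-4-hydroxy-10-methyl-3-methylidene-2-oxo-2,3,3a,4,7,8,11,11a-octahydrocyclodeca[b]furan-6-yl]methyl (2E)-4-hydroxy-2-methylbut-2-enoate (CNP0326626.1) | C=C1C(=O)O[C@H]2C/C(C)=C/CC/C(COC(=O)/C(C)=C/CO)=C/[C@@H](O)[C@H]12 | target

**Step count and risks**

Total steps: 24. Longest linear sequence: 16 steps (1–4, 7–10, 15, 18–24).

Steps most likely to fail:

1. Step 23. In the ten-membered transition state the aldehyde may be attacked on the wrong face, so that the C6 epimer forms, and intermolecular allylation may compete with closure of the strained E,E-ring. Fallback: the route sets out from 35. If cyclisation under the chromium conditions delivers mainly the 6-epi alcohol F1, it would be oxidised without base (Dess–Martin periodinane, NaHCO3, CH2Cl2, 0 °C, so that the C7–H between ketone and enoate is not enolised) to the macrocyclic C6 enone F2. A reagent-controlled 1,2-reduction ((R)-Me-CBS, catecholborane, toluene, −78 °C) would then be expected to give 37, where the route is rejoined. The C6 configuration is then set by hydride transfer and not in the C–C bond formation.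

2. Step 15. Transmetalation of the electron-poor α-acyloxymethylzinc may be slow, and Pd(0) may ionise the newly formed allylic ester, with loss of the side chain. Fallback: from 19, Kosugi–Migita–Stille hydroxymethylation with (tributylstannyl)methanol (Pd(PPh3)4, dioxane, 80 °C) would give the allylic diol F3. Its primary allylic hydroxyl would then be esterified in preference to the secondary C8–OH with acid 23 (DIC, cat. DMAP, CH2Cl2, −20 °C), which rejoins the route at 27. Here C4–C15 is made with a one-carbon unit and the ester bond is formed afterwards.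

3. Step 19. Ring closure onto the 1,1-disubstituted, electron-poor acrylate may be slower than catalyst decay or intermolecular metathesis. Fallback: from 27, acylation with acryloyl chloride (Et3N, CH2Cl2, −78 °C) would give the acrylate F4. Ring-closing metathesis of this unhindered acrylate (Grubbs second-generation catalyst, CH2Cl2, 40 °C) would give the α-unsubstituted butenolide F5. Morita–Baylis–Hillman hydroxymethylation (aqueous formaldehyde, PBu3, THF) would then give the α-(hydroxymethyl)butenolide F6, and removal of the C6 silyl ether (PPTS, MeOH/CH2Cl2, 0 °C) rejoins the route at 33. C13 is thus introduced after the five-membered ring exists.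

**Further compounds**

F1 | step 23 | [(3aS,4S,5Z,9E,11aS)-4-hydroxy-10-methyl-3-methylidene-2-oxo-2,3,3a,4,7,8,11,11a-octahydrocyclodeca[b]furan-6-yl]methyl (2E)-4-[(tert-butyldimethylsilyl)oxy]-2-methylbut-2-enoate (C6 epimer of 37) | C=C1C(=O)O[C@H]2C/C(C)=C/CC/C(COC(=O)/C(C)=C/CO[Si](C)(C)C(C)(C)C)=C/[C@H](O)[C@H]12
F2 | step 23 | [(3aR,5Z,9E,11aS)-10-methyl-3-methylidene-2,4-dioxo-2,3,3a,4,7,8,11,11a-octahydrocyclodeca[b]furan-6-yl]methyl (2E)-4-[(tert-butyldimethylsilyl)oxy]-2-methylbut-2-enoate | C=C1C(=O)O[C@H]2C/C(C)=C/CC/C(COC(=O)/C(C)=C/CO[Si](C)(C)C(C)(C)C)=C/C(=O)[C@H]12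
F3 | step 15 | (2Z)-2-[(3E,6S)-6-hydroxy-4-methylocta-3,7-dien-1-yl]-4-[(triethylsilyl)oxy]but-2-en-1-ol | O[C@H](C=C)C/C(C)=C/CC/C(CO)=C/CO[Si](CC)(CC)CC
F4 | step 19 | (2Z)-2-[(3E,6S)-4-methyl-6-(prop-2-enoyloxy)octa-3,7-dien-1-yl]-4-[(triethylsilyl)oxy]but-2-en-1-yl (2E)-4-[(tert-butyldimethylsilyl)oxy]-2-methylbut-2-enoate | C=CC(=O)O[C@H](C=C)C/C(C)=C/CC/C(COC(=O)/C(C)=C/CO[Si](C)(C)C(C)(C)C)=C/CO[Si](CC)(CC)CC
F5 | step 19 | (2Z)-2-{(3E)-4-methyl-5-[(2S)-5-oxo-2,5-dihydrofuran-2-yl]pent-3-en-1-yl}-4-[(triethylsilyl)oxy]but-2-en-1-yl (2E)-4-[(tert-butyldimethylsilyl)oxy]-2-methylbut-2-enoate | O1[C@H](C=CC1=O)C/C(C)=C/CC/C(COC(=O)/C(C)=C/CO[Si](C)(C)C(C)(C)C)=C/CO[Si](CC)(CC)CC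
F6 | step 19 | (2Z)-2-{(3E)-5-[(2S)-4-(hydroxymethyl)-5-oxo-2,5-dihydrofuran-2-yl]-4-methylpent-3-en-1-yl}-4-[(triethylsilyl)oxy]but-2-en-1-yl (2E)-4-[(tert-butyldimethylsilyl)oxy]-2-methylbut-2-enoate | O1[C@H](C=C(CO)C1=O)C/C(C)=C/CC/C(COC(=O)/C(C)=C/CO[Si](C)(C)C(C)(C)C)=C/CO[Si](CC)(CC)CC
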